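**Two runs.** The gap between L and Q is wider in the north-west run at 75 °C, 45.9% against 24.8% after 8.00 min, than in the south-east run at 108 °C, 34.7% against 28.3% after 4.00 min.

| flask | G | J | E | Z | temperature | remark | time |
|---|---|---|---|---|---|---|---|
| north-west | 0.025 M | 0.025 M | 0.050 M | 0.19 mM | 75 °C | run made earlier |  |
| south-east | 0.038 M | 0.038 M | 0.050 M | 0.19 mM | 108 °C | run made earlier |  |
| Tuesday's | 0.050 M | 0.050 M | 0.0500 M | 0.19 mM | 120 °C |  | 4.0 min |
| Thursday's | 0.050 M | 0.050 M | 0.0500 M | 0.19 mM | 90 °C |  | 4.0 min |
| Saturday's | 0.050 M | 0.050 M | 0.0500 M | 0.19 mM | 60 °C |  | 4.0 min |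

| run | time / min | L / % | Q / % |
|---|---|---|---|
| north-west | 2.00 | 40.3 | 16.7 |
| north-west | 3.00 | 41.2 | 20.1 |
| north-west | 5.00 | 44.7 | 23.6 |
| north-west | 8.00 | 45.9 | 24.8 |
| north-west | 12.0 | 47.6 | 30.4 |
| north-west | 25.0 | 48.1 | 33.9 |
| south-east | 0.333 | 17.0 | 12.1 |
| south-east | 0.833 | 23.5 | 18.3 |
| south-east | 1.50 | 29.4 | 22.3 |
| south-east | 2.50 | 32.7 | 25.1 |
| south-east | 4.00 | 34.7 | 28.3 |
| south-east | 5.00 | 36.4 | 27.4 |

(each reading ± 1 percentage point)

- Z is single-handed; G and J are mirror images of each other, charged as a racemate, each of them at the stated concentration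
- an excess is the difference of the two amounts in percent of their sum
- an excess is below zero if the other one leads

- the flask with the highest excess of L over Q ("all alike" if they lie within 1.5 percentage points) (Tuesday's / Thursday's / Saturday's / all alike)
- excess of L over Q at the end, Tuesday's
- excess of L over Q at the end, Thursday's
- excess of L over Q at the end, Saturday's

**One quotient.** If G and J are each consumed in proportion to their own amount, with E and Z common to both, then ln(G left)/ln(J left), as fractions of own charge, holds steady along a run. This is the selectivity factor, s. Replacing each curve by its mean over the readings gives 3.45 for the north-west run and 1.50 for the south-east run.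

**Three temperatures.** A straight line of ln s against temperature through these means gives 5.05 for Saturday's flask and 1.10 for Tuesday's. Thursday's selectivity factor, the quotient expected at its temperature, is 2.36.

**End point.** E, the limiting reagent, is half of G and J together. Once E is used up, G left and J left therefore add up to one, and their difference is the excess. G left is J left raised to the power s, so a trial J left of 0.7, corrected once along the slope, gives 3.70% for Tuesday's flask, 29.3% for Thursday's and 52.3% for Saturday's, assuming E is gone by 4.0 min.

**Weak link.** The mean is the doubtful step, since the quotients of the north-west run scatter, up and down between 4.03 at 2.00 min and 2.89 at 25.0 min, and the logarithm magnifies a reading's scatter of 1 percentage point where G left is small. Dividing summed logarithms instead gives 3.34 and 1.50. Saturday's s becomes 4.81 and its excess 50.8%, a shift smaller than the gap to Thursday's flask.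

**The forecast.** It gives 6%, 30% and 55% for Tuesday's, Thursday's and Saturday's flasks, and names Saturday's: “The coldest flask wins.” Each figure stands above this reckoning.

**The flasks.** They give 6.28%, 29.1% and 53.0%, and Saturday's leads.

    E + Z + G → Z + L (k = 3700 M⁻² s⁻¹, Ea = 17.0 kJ mol⁻¹)
    E + Z + J → Z + Q (k = 1600 M⁻² s⁻¹, Ea = 43.0 kJ mol⁻¹)
    Z ⇌ X (K = 1.50, k = 0.0300 s⁻¹, Ea = 103 kJ mol⁻¹, ΔH = −38.0 kJ mol⁻¹)
    E + Z → D (k = 0.0710 M⁻¹ s⁻¹, Ea = 53.0 kJ mol⁻¹)
    (constants at 90 °C)

In Thursday's flask the reaction of G uses E 2.3 times as fast as that of J at the start, and 1.4 times as fast at 4.00 min. Half of the turnover of G up to that time is done by 0.302 min. The 39% of G and 66% of J left there give s = 2.31, beside the expected 2.36. The neighbour flask with 0.20 M of E ends at an excess of 4.36%, and its 0.35% of G and 8.7% of J left give s = 2.32.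

The runs were generated by integration for substances that don't exist; noise was put on by code.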